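Its constants belong to no real substance; what happens was integrated by code.

E, the product with both ligands exchanged, is what to watch, and at rest one ratio ties it to X and L.

    X + G ⇌ D + L (K1 = 1.7, k1 = 0.32 M⁻¹ min⁻¹)
    L + G ⇌ D + E (K2 = 25, k2 = 0.53 M⁻¹ min⁻¹)
    L ⇌ Q (K3 = 2.0, k3 = 0.022 min⁻¹)
    X ⇌ J (K4 = 0.76, k4 = 0.025 min⁻¹)

X 0.10 M (fed, over 2.5 h); G 0.0900 M; time 30 h

- the reaction counts as stopped when no species that holds the X changes by six tenths of a point or more over the second half of the time
- run time (flask): 30 h

1. which holds at 30 h: what has brought the reaction to rest, or that it has not come to rest (forward and back rates have come level / it is still moving / G has run out first / all of X has reacted)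
2. how much L there is at 30 h, in percent of the X charged
3. how much E there is at 30 h, in percent of the X charged
4. how much Q there is at 30 h, in percent of the X charged
5. amount of L if the flask were left three thousand times as long, in percent of the X charged

1. I write x, l and e for X, L and E as fractions of the X charged. Dividing the constant of the second exchange by that of the first removes G and D, so at rest e·x/(l·l) equals 14.7. This is the exchange ratio, the usual disproportionation constant of L into X and E.

2. Two equal sites filled at random give a ratio of 0.250, which I take as the zero of the scale. This flask stands 58.8 times above that zero, so at rest it favours X and E over L.

3. At the start, X arrives at 0.400 h⁻¹ of the charge. Its forward half-lives, 0.401 h by the first step at the charged G and 0.462 h towards J, are shorter than the feed of 2.5 h. So I expect L and J to rise with the feed from the first minutes, not after X has piled up.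

4. The knee comes when the feed ends at 2.5 h. At the charged G, L goes on to E with a forward half-life of 0.242 h, which is shorter than the 0.525 h it takes towards Q. But that half-life lengthens as G is used, and the two forward rates are level once G has fallen to 46.1% of its charge.

5. At rest e/l equals the ratio times l/x, so E stands above L once l/x exceeds 0.0680. Each E takes two G, so the G charged allows E of at most 45.0% of the X charged, which is less than the whole charge, and G is the limiting reagent for E.

6. At rest J and Q stand in fixed proportions to X and L, so they leave the ratio untouched. My reckoning stops here, because the level of each species needs a balance of G that I do not solve by hand.

7. The forecast says forward and back rates have come level, with L 7.4% (6.8% to 8%), E 28% (26% to 30%), Q 14.7% (13.5% to 16%) and L after the long wait 7.4% (7% to 7.8%), "so neither X nor G runs out".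

8. The flask gives forward and back rates have come level, with L 7.35%, E 28.0%, Q 14.7% and L after the long wait 7.35%.

9. With X at 28.4%, the readings of this flask give e·x/(l·l) = 14.7, against the exchange ratio of 14.7. In a second flask with 0.025 M of X and the same G, X ends at 2.11% and L at 3.51%. The ratio then asks for E of 85.8%, and that flask holds 85.8%. In the recipe flask, E stays at 28.0% partly because D and E go back to L and G: without that way back the run no longer ends the same way, and E reaches 41.6%, which makes up 19% of what is missing.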